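**Retrosynthetic overview**
1. The halves are joined last at C9–C11 by B-alkyl Suzuki–Miyaura coupling of a ring B enol triflate (rings A/B) with the 9-BBN adduct of a C13-vinyl diene (rings D/E); the C8=C9 alkene left by the coupling is then converted into the C8 exocyclic methylene (hydroboration, oxidation, Wittig).
2. Ring A is closed onto ring B in one flask from a silyl enol ether and acrolein: C1–C10 by Mukaiyama–Michael addition, C3–C4 by iron-hydride hydrogen-atom-transfer radical addition of an isopropenyl group to the new aldehyde.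
3. Enabling feature: in ring A the quaternary carbons C10 (methyl-bearing ring fusion, α to a C9 carbonyl of ring B) and C4 (gem-dimethyl, the internal carbon of an isopropenyl group on C5) stand 1,3 across C5 and are bridged by C1–C2–C3 ending in the C3 carbinol, which is acrolein.
4. Ring B is 2-methylcyclohex-2-enone (asymmetric conjugate addition sets C5); ring E comes from an amine-catalysed annulation, ring D from a Diels–Alder reaction of isoprene on the ring E enone.
5. Order of ring formation: B (purchased), A (key step); E, D; union last.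

Key step: step 2

Remark on the chemistry: carbon numbers follow the ursane skeleton of the target (C3 carbinol, C4 gem-dimethyl carbon, C8 methylene-bearing carbon, C13=C14 ring D alkene); the ligand antipode in step 1 and the amine pseudoenantiomer in step 5 are taken to be those that give the drawn configurations.

Step 1
Reactants: 1 2-methylcyclohex-2-en-1-one; 2 prop-1-en-2-ylmagnesium bromide
Product: 4 trimethyl{[(3S)-2-methyl-3-(prop-1-en-2-yl)cyclohex-1-en-1-yl]oxy}silane, via bromomagnesium enolate 3 (not isolated)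
Conditions: CuBr·SMe2 (5 mol %), Josiphos ligand 1-[2-(diphenylphosphino)ferrocenyl]ethyldicyclohexylphosphine (6 mol %, enantiomer as required for 4), t-BuOMe, −78 °C; then Me3SiCl, Et3N, −78 to 0 °C
Reagents that add atoms: chlorotrimethylsilane, C[Si](C)(C)Cl
Why: Copper-catalysed asymmetric conjugate addition of a Grignard reagent to a cyclic enone should set C5 as (S) under ligand control, and O-silylation of the regiodefined magnesium enolate (enolate trapping) fixes the double bond between C9 and C10 so that C10 is the only nucleophilic carbon in step 2.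

Step 2
Reactants: 4 trimethyl{[(3S)-2-methyl-3-(prop-1-en-2-yl)cyclohex-1-en-1-yl]oxy}silane; 5 prop-2-enal
Product: 7 (4aS,6S,8aS)-6-hydroxy-5,5,8a-trimethyl-3,4,4a,5,6,7,8,8a-octahydronaphthalen-1(2H)-one, via keto aldehyde 6 (not isolated)
Conditions: [Bn2NH2][O2CCF3] (20 mol %), H2O (2 equiv), CH2Cl2, −20 °C, then argon purge to remove excess 5; then EtOH, Fe(acac)3 (50 mol %), PhSiH3 (2.5 equiv), 60 °C
Reagents that add atoms: none
Why: Proposed new method: iminium activation of acrolein by the secondary ammonium salt should make silyl enol ether 4 add in the 1,4 sense through C10 (Mukaiyama–Michael addition), hydrolysis releasing keto aldehyde 6; the iron hydride formed from Fe(acac)3 and PhSiH3 then transfers a hydrogen atom to the CH2 terminus of the isopropenyl group, the tertiary C4 radical adds to the aldehyde carbon and the alkoxy radical is reduced to the C3 alkoxide. The closest known reaction types are the amine-catalysed Mukaiyama–Michael addition of enol silanes to enals and the iron-hydride hydrogen-atom-transfer cyclization of alkene-tethered ketones; their union in one flask and the aldehyde acceptor are new. Ring A closes by 6-exo-trig radical addition to C=O through a chair transition state. C10 is set by the C5 stereocentre (the pseudoaxial isopropenyl group shields one face of the C9=C10 enol ether, so C1 enters trans to it, the trans-decalin relationship), and C3 should form with the oxygen equatorial (3β) because the radical addition is reversible and the less hindered equatorial alkoxy radical is trapped. The step needs 1,4- over 1,2-addition to acrolein (secured by the iminium ion), bond formation at C10 and not C8 (secured by the enol ether position fixed in step 1) and one orientation of the three-carbon unit (only C10 is nucleophilic in the first stage, only C4 becomes a radical in the second, and attack of that radical on the C9 ketone would need a four-membered ring).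

Step 3
Reactants: 7 (4aS,6S,8aS)-6-hydroxy-5,5,8a-trimethyl-3,4,4a,5,6,7,8,8a-octahydronaphthalen-1(2H)-one
Product: 8 (4aS,6S,8aS)-6-[(tert-butyldimethylsilyl)oxy]-5,5,8a-trimethyl-3,4,4a,5,6,7,8,8a-octahydronaphthalen-1(2H)-one
Conditions: t-BuMe2SiOTf, 2,6-lutidine, CH2Cl2, 0 °C
Reagents that add atoms: tert-butyldimethylsilyl trifluoromethanesulfonate, CC(C)(C)[Si](C)(C)OS(=O)(=O)C(F)(F)F
Why: Silylation of the hindered equatorial 3β-alcohol with a silyl triflate and a hindered base (silyl ether protection) should leave the C9 ketone untouched and creates no stereocentre.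

Step 4
Reactants: 8 (4aS,6S,8aS)-6-[(tert-butyldimethylsilyl)oxy]-5,5,8a-trimethyl-3,4,4a,5,6,7,8,8a-octahydronaphthalen-1(2H)-one
Product: 10 (4aS,6S,8aS)-6-[(tert-butyldimethylsilyl)oxy]-5,5,8a-trimethyl-3,4,4a,5,6,7,8,8a-octahydronaphthalen-1-yl trifluoromethanesulfonate, via potassium enolate 9 (not isolated)
Conditions: KN(SiMe3)2, THF, −78 °C; then PhNTf2, −78 to 0 °C
Reagents that add atoms: N-phenylbis(trifluoromethanesulfonimide), O=S(=O)(N(c1ccccc1)S(=O)(=O)C(F)(F)F)C(F)(F)F
Why: C10 is quaternary, so the amide base can deprotonate only at C8, and O-triflation of that enolate (enol triflate formation) gives the C8=C9 triflate regiospecifically without forming a stereocentre.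

Step 5
Reactants: 11 tert-butyl 3-oxopentanoate; 12 (E)-2-methylbut-2-enal
Product: 14 (4S,5R)-2,4,5-trimethylcyclohex-2-en-1-one, via Michael adduct 13 (not isolated)
Conditions: 9-amino-9-deoxy-epi-quinine or 9-amino-9-deoxy-epi-quinidine (20 mol %, whichever leads to 14), CF3CO2H (40 mol %), toluene, 25 °C; then p-TsOH·H2O (20 mol %), 80 °C
Reagents that add atoms: none
Why: Proposed new method: the primary amine should condense with the α-branched enal 12 to an iminium ion to which β-keto ester 11 adds (C20 set by the catalyst), and acid then drives intramolecular aldol condensation, loss of the tert-butyl ester as isobutene and CO2 and equilibration of the γ-stereocentre C19 to the trans-4,5-dimethyl enone, the closest known reaction type being the amine-catalysed Michael/aldol annulation of β-keto esters with β-substituted enals to 5-substituted cyclohexenones, extended here to an α-branched enal by primary-amine iminium catalysis.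

Step 6
Reactants: 14 (4S,5R)-2,4,5-trimethylcyclohex-2-en-1-one; 15 2-methylbuta-1,3-diene
Product: 16 (3R,4S,4aR,8aR)-3,4,6,8a-tetramethyl-3,4,4a,5,8,8a-hexahydronaphthalen-1(2H)-one
Conditions: EtAlCl2 (30 mol %), toluene, −20 to 25 °C
Reagents that add atoms: none
Why: In this Lewis-acid-catalysed Diels–Alder reaction of a 2-methylcyclohexenone, isoprene should add with its methyl-bearing carbon para to C17 and to the face of the C17=C18 double bond anti to the adjacent C19 methyl group, which sets C17 and C18 (cis ring fusion, C17 methyl and H-18 cis to the C19 methyl).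

Step 7
Reactants: 16 (3R,4S,4aR,8aR)-3,4,6,8a-tetramethyl-3,4,4a,5,8,8a-hexahydronaphthalen-1(2H)-one
Product: 17 (1S,2R,4aR,8aR)-1,2,4a,7-tetramethyl-1,2,3,4,4a,5,8,8a-octahydronaphthalene
Conditions: N2H4·H2O, KOH, diethylene glycol, 200 °C
Reagents that add atoms: none
Why: Wolff–Kishner reduction (Huang-Minlon conditions) removes the C22 carbonyl once it has activated the dienophile, and no stereocentre is epimerisable because the α-carbon C17 is quaternary.

Step 8
Reactants: 17 (1S,2R,4aR,8aR)-1,2,4a,7-tetramethyl-1,2,3,4,4a,5,8,8a-octahydronaphthalene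
Product: 19 (4aR,7R,8S,8aR)-2,4a,7,8-tetramethyl-4a,5,6,7,8,8a-hexahydronaphthalen-1(4H)-one, via allylic alcohol 18 (not isolated)
Conditions: SeO2 (1.1 equiv), 1,4-dioxane, 80 °C; then Dess–Martin periodinane, CH2Cl2, 0 °C
Reagents that add atoms: selenium dioxide, O=[Se]=O
Why: Selenium dioxide allylic oxidation (ene reaction then 2,3-sigmatropic shift) should attack the ring CH2 (C13) next to the more substituted alkene carbon C14, and oxidation of the epimeric alcohols gives the 2-methyl enone, in which C18 can equilibrate only to the required cis-fused isomer that keeps both ring E methyl groups equatorial.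

Step 9
Reactants: 19 (4aR,7R,8S,8aR)-2,4a,7,8-tetramethyl-4a,5,6,7,8,8a-hexahydronaphthalen-1(4H)-one
Product: 21 (4aR,7R,8S,8aR)-2,4a,7,8-tetramethyl-3,4,4a,5,6,7,8,8a-octahydronaphthalen-1-yl trifluoromethanesulfonate, via lithium enolate 20 (not isolated)
Conditions: Li[HB(s-Bu)3], THF, −78 °C; then PhNTf2, −78 to 0 °C
Reagents that add atoms: N-phenylbis(trifluoromethanesulfonimide), O=S(=O)(N(c1ccccc1)S(=O)(=O)C(F)(F)F)C(F)(F)F
Why: 1,4-Reduction of the enone by the bulky borohydride gives the C13–C14 enolate regiospecifically, and its O-triflation (enol triflate formation) fixes the tetrasubstituted C13=C14 double bond without enolising C18.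

Step 10
Reactants: 21 (4aR,7R,8S,8aR)-2,4a,7,8-tetramethyl-3,4,4a,5,6,7,8,8a-octahydronaphthalen-1-yl trifluoromethanesulfonate
Product: 22 (4aR,7R,8S,8aR)-1-ethenyl-2,4a,7,8-tetramethyl-3,4,4a,5,6,7,8,8a-octahydronaphthalene
Conditions: tributyl(vinyl)stannane, Pd(PPh3)4 (5 mol %), LiCl, THF, 65 °C
Reagents that add atoms: tributyl(vinyl)stannane, C=C[Sn](CCCC)(CCCC)CCCC
Why: Stille coupling of the enol triflate with a vinylstannane installs C11 and C12 as a vinyl group on C13 and touches no stereocentre.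

Step 11
Reactants: 22 (4aR,7R,8S,8aR)-1-ethenyl-2,4a,7,8-tetramethyl-3,4,4a,5,6,7,8,8a-octahydronaphthalene; 10 (4aS,6S,8aS)-6-[(tert-butyldimethylsilyl)oxy]-5,5,8a-trimethyl-3,4,4a,5,6,7,8,8a-octahydronaphthalen-1-yl trifluoromethanesulfonate
Product: 24 tert-butyldimethylsilyl ether of 26-nor-8,14-secoursa-8,13-dien-3β-ol, via B-alkyl-9-BBN 23 (not isolated)
Conditions: 9-BBN-H, THF, 25 °C; then 10, PdCl2(dppf) (10 mol %), AsPh3, Cs2CO3, DMF–H2O, 50 °C
Reagents that add atoms: none
Why: 9-BBN should add to the terminal vinyl group of the diene with boron on C11 (anti-Markovnikov hydroboration), and B-alkyl Suzuki–Miyaura coupling of this primary alkylborane with enol triflate 10 forms the C9–C11 bond that joins the halves without forming a stereocentre.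

Step 12
Reactants: 24 tert-butyldimethylsilyl ether of 26-nor-8,14-secoursa-8,13-dien-3β-ol
Product: 26 3β-[(tert-butyldimethylsilyl)oxy]-26-nor-8,14-secours-13-en-8α-ol, via alkylborane 25 (not isolated)
Conditions: BH3·THF (1.2 equiv), THF, 0 to 25 °C; then NaOH, H2O2, 0 °C
Reagents that add atoms: hydrogen peroxide, OO
Why: In this hydroboration–oxidation borane should add to the trisubstituted C8=C9 double bond in preference to the tetrasubstituted C13=C14 one and from the α face opposite the axial C10 methyl group, placing hydrogen on C9 (9α-H) and oxygen on C8.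

Step 13
Reactants: 26 3β-[(tert-butyldimethylsilyl)oxy]-26-nor-8,14-secours-13-en-8α-ol
Product: 27 3β-[(tert-butyldimethylsilyl)oxy]-26-nor-8,14-secours-13-en-8-one
Conditions: Dess–Martin periodinane, CH2Cl2, 0 to 25 °C
Reagents that add atoms: none
Why: Dess–Martin oxidation of the secondary alcohol gives the C8 ketone, and C9, now epimerisable, has the required configuration (equatorial side chain, 9α-H) as its thermodynamically preferred one.

Step 14
Reactants: 27 3β-[(tert-butyldimethylsilyl)oxy]-26-nor-8,14-secours-13-en-8-one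
Product: 28 tert-butyldimethylsilyl ether of 8,14-secoursa-8(26),13-dien-3β-ol
Conditions: Ph3PCH3Br, KOt-Bu, toluene, 90 °C
Reagents that add atoms: methyltriphenylphosphonium bromide, C[P+](c1ccccc1)(c1ccccc1)c1ccccc1.[Br-]
Why: Wittig methylenation with excess ylide at elevated temperature should convert the hindered C8 ketone into the exocyclic C8=C26 methylene, and any base-mediated equilibration at C9 can only favour the equatorial side chain.

Step 15
Reactants: 28 tert-butyldimethylsilyl ether of 8,14-secoursa-8(26),13-dien-3β-ol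
Product: 29 8,14-secoursa-8(26),13-dien-3β-ol (CNP0210309.1)
Conditions: Bu4NF, THF, 50 °C
Reagents that add atoms: none
Why: Fluoride cleaves the silyl ether (desilylation) and releases the 3β-hydroxy group without affecting either alkene.

**Compound list**
1 | 2-methylcyclohex-2-en-1-one | CC1=CCCCC1=O | starting material
2 | prop-1-en-2-ylmagnesium bromide (isopropenylmagnesium bromide) | CC(=C)[Mg]Br | starting material
3 | bromomagnesium (3S)-2-methyl-3-(prop-1-en-2-yl)cyclohex-1-en-1-olate | C1CC[C@@H](C(C)=C)C(C)=C1O[Mg]Br | intermediate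
4 | trimethyl{[(3S)-2-methyl-3-(prop-1-en-2-yl)cyclohex-1-en-1-yl]oxy}silane | C1CC[C@@H](C(C)=C)C(C)=C1O[Si](C)(C)C | intermediate
5 | prop-2-enal (acrolein) | C=CC=O | starting material
6 | 3-[(1S,6S)-1-methyl-2-oxo-6-(prop-1-en-2-yl)cyclohexyl]propanal | C1CC[C@@H](C(C)=C)[C@@](CCC=O)(C)C1=O | intermediate
7 | (4aS,6S,8aS)-6-hydroxy-5,5,8a-trimethyl-3,4,4a,5,6,7,8,8a-octahydronaphthalen-1(2H)-one (rings A/B: 3β-OH, 5α-H, 10β-CH3, C9 ketone) | C1CC[C@H]2C(C)(C)[C@@H](O)CC[C@]2(C)C1=O | intermediate
8 | (4aS,6S,8aS)-6-[(tert-butyldimethylsilyl)oxy]-5,5,8a-trimethyl-3,4,4a,5,6,7,8,8a-octahydronaphthalen-1(2H)-one | C1CC[C@H]2C(C)(C)[C@@H](O[Si](C)(C)C(C)(C)C)CC[C@]2(C)C1=O | intermediate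
9 | potassium (4aS,6S,8aS)-6-[(tert-butyldimethylsilyl)oxy]-5,5,8a-trimethyl-3,4,4a,5,6,7,8,8a-octahydronaphthalen-1-olate | C=1CC[C@H]2C(C)(C)[C@@H](O[Si](C)(C)C(C)(C)C)CC[C@]2(C)C=1O[K] | intermediate
10 | (4aS,6S,8aS)-6-[(tert-butyldimethylsilyl)oxy]-5,5,8a-trimethyl-3,4,4a,5,6,7,8,8a-octahydronaphthalen-1-yl trifluoromethanesulfonate | C=1CC[C@H]2C(C)(C)[C@@H](O[Si](C)(C)C(C)(C)C)CC[C@]2(C)C=1OS(=O)(=O)C(F)(F)F | intermediate
11 | tert-butyl 3-oxopentanoate | CCC(=O)CC(=O)OC(C)(C)C | starting material
12 | (E)-2-methylbut-2-enal | C/C=C(C)/C=O | starting material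
13 | tert-butyl (3S)-3,4-dimethyl-5-oxo-2-propanoylpentanoate (epimers at C2 and C4) | CCC(=O)C(C(=O)OC(C)(C)C)[C@@H](C)C(C)C=O | intermediate
14 | (4S,5R)-2,4,5-trimethylcyclohex-2-en-1-one | O=C1C[C@@H](C)[C@H](C)C=C1C | intermediate
15 | 2-methylbuta-1,3-diene (isoprene) | C=CC(C)=C | starting material
16 | (3R,4S,4aR,8aR)-3,4,6,8a-tetramethyl-3,4,4a,5,8,8a-hexahydronaphthalen-1(2H)-one | C1C(C)=CC[C@@]2(C)C(=O)C[C@@H](C)[C@H](C)[C@@H]12 | intermediate
17 | (1S,2R,4aR,8aR)-1,2,4a,7-tetramethyl-1,2,3,4,4a,5,8,8a-octahydronaphthalene | C1C(C)=CC[C@@]2(C)CC[C@@H](C)[C@H](C)[C@@H]12 | intermediate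
18 | (4aR,7R,8S,8aR)-2,4a,7,8-tetramethyl-1,4,4a,5,6,7,8,8a-octahydronaphthalen-1-ol (both C1 epimers) | OC1C(C)=CC[C@@]2(C)CC[C@@H](C)[C@H](C)[C@@H]12 | intermediate
19 | (4aR,7R,8S,8aR)-2,4a,7,8-tetramethyl-4a,5,6,7,8,8a-hexahydronaphthalen-1(4H)-one | O=C1C(C)=CC[C@@]2(C)CC[C@@H](C)[C@H](C)[C@@H]12 | intermediate
20 | lithium (4aR,7R,8S,8aR)-2,4a,7,8-tetramethyl-3,4,4a,5,6,7,8,8a-octahydronaphthalen-1-olate | [Li]OC1=C(C)CC[C@@]2(C)CC[C@@H](C)[C@H](C)[C@@H]12 | intermediate
21 | (4aR,7R,8S,8aR)-2,4a,7,8-tetramethyl-3,4,4a,5,6,7,8,8a-octahydronaphthalen-1-yl trifluoromethanesulfonate | FC(F)(F)S(=O)(=O)OC1=C(C)CC[C@@]2(C)CC[C@@H](C)[C@H](C)[C@@H]12 | intermediate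
22 | (4aR,7R,8S,8aR)-1-ethenyl-2,4a,7,8-tetramethyl-3,4,4a,5,6,7,8,8a-octahydronaphthalene | C=CC1=C(C)CC[C@@]2(C)CC[C@@H](C)[C@H](C)[C@@H]12 | intermediate
23 | 9-{2-[(4aR,7R,8S,8aR)-2,4a,7,8-tetramethyl-3,4,4a,5,6,7,8,8a-octahydronaphthalen-1-yl]ethyl}-9-borabicyclo[3.3.1]nonane | C(CC1=C(C)CC[C@@]2(C)CC[C@@H](C)[C@H](C)[C@@H]12)B1C2CCCC1CCC2 | intermediate
24 | tert-butyldimethylsilyl ether of 26-nor-8,14-secoursa-8,13-dien-3β-ol (C8=C9 and C13=C14 alkenes, 5α-H, 10β-CH3) | C=1CC[C@H]2C(C)(C)[C@@H](O[Si](C)(C)C(C)(C)C)CC[C@]2(C)C=1CCC1=C(C)CC[C@@]2(C)CC[C@@H](C)[C@H](C)[C@@H]12 | intermediate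
25 | 8α-borane adduct of 24 (C8–BH2, 9α-H) | [BH2][C@@H]1CC[C@H]2C(C)(C)[C@@H](O[Si](C)(C)C(C)(C)C)CC[C@]2(C)[C@H]1CCC1=C(C)CC[C@@]2(C)CC[C@@H](C)[C@H](C)[C@@H]12 | intermediate
26 | 3β-[(tert-butyldimethylsilyl)oxy]-26-nor-8,14-secours-13-en-8α-ol (9α-H) | O[C@@H]1CC[C@H]2C(C)(C)[C@@H](O[Si](C)(C)C(C)(C)C)CC[C@]2(C)[C@H]1CCC1=C(C)CC[C@@]2(C)CC[C@@H](C)[C@H](C)[C@@H]12 | intermediate
27 | 3β-[(tert-butyldimethylsilyl)oxy]-26-nor-8,14-secours-13-en-8-one (9α-H) | O=C1CC[C@H]2C(C)(C)[C@@H](O[Si](C)(C)C(C)(C)C)CC[C@]2(C)[C@H]1CCC1=C(C)CC[C@@]2(C)CC[C@@H](C)[C@H](C)[C@@H]12 | intermediate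
28 | tert-butyldimethylsilyl ether of 8,14-secoursa-8(26),13-dien-3β-ol | C=C1CC[C@H]2C(C)(C)[C@@H](O[Si](C)(C)C(C)(C)C)CC[C@]2(C)[C@H]1CCC1=C(C)CC[C@@]2(C)CC[C@@H](C)[C@H](C)[C@@H]12 | intermediate
29 | 8,14-secoursa-8(26),13-dien-3β-ol (CNP0210309.1) | C=C1CC[C@H]2C(C)(C)[C@@H](O)CC[C@]2(C)[C@H]1CCC1=C(C)CC[C@@]2(C)CC[C@@H](C)[C@H](C)[C@@H]12 | target

**Step count and risks**
Total: 15 steps (steps 1–4 left half, steps 5–10 right half, steps 11–15 union and finish). Longest linear sequence: 11 steps (steps 5–15, from 11 and 12).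

Steps most likely to fail:

Step 2 (Proposed new method). What may go wrong: protodesilylation of the enol ether before the carbon–carbon bond forms, 1,2-addition to acrolein, reduction of the tertiary radical by hydrogen-atom transfer faster than its addition to the aldehyde, or poor facial selectivity at C3. The fallback sets out from 4 and returns at 7, with both bonds made stepwise by known reactions. MeLi (THF, 0 °C) would convert 4 into its lithium enolate, which would be alkylated at C10, trans to the isopropenyl group, with 2-(2-iodoethyl)-1,3-dioxolane (DMPU) to give (2S,3S)-2-[2-(1,3-dioxolan-2-yl)ethyl]-2-methyl-3-(prop-1-en-2-yl)cyclohexan-1-one F1. Aqueous HCl in THF would unmask keto aldehyde 6, now isolated. HBr in CH2Cl2 at −78 °C would add to the isopropenyl group in the Markovnikov sense to give 3-[(1S,6R)-6-(2-bromopropan-2-yl)-1-methyl-2-oxocyclohexyl]propanal F2. Slow addition of Bu3SnH with AIBN (benzene, 80 °C) would generate the same tertiary C4 radical from the bromide and close ring A by the known 6-exo cyclization of alkyl radicals onto aldehydes, giving 7.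

Step 5 (Proposed new method). What may go wrong: slow iminium formation with the α-branched enal and weak enantiofacial control in the Michael addition. The fallback sets out from 11 and 12 and returns at 14. Base-mediated Michael addition (KOt-Bu, 10 mol %, t-BuOH) followed by p-TsOH in toluene at 80 °C would give the racemic trans enone rac-(4S,5R)-2,4,5-trimethylcyclohex-2-en-1-one F3. Luche reduction (NaBH4, CeCl3·7H2O, MeOH, −78 °C) would give rac-(1S,4S,5R)-2,4,5-trimethylcyclohex-2-en-1-ol F4. Lipase-catalysed acylation (Candida antarctica lipase B, vinyl acetate) would resolve F4 kinetically, and (1S,4S,5R)-2,4,5-trimethylcyclohex-2-en-1-ol F5 would be collected; it is taken here to be the enantiomer left unacylated, and otherwise would be freed from its acetate with K2CO3 in MeOH. Oxidation of F5 with MnO2 would give 14.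

Step 12. What may go wrong: competing hydroboration of the tetrasubstituted C13=C14 alkene, or no reaction at the hindered C8=C9 alkene. The fallback sets out from 8 and returns at 27; it introduces the C8 oxygen before the coupling so that no hydroboration is needed.
- KN(SiMe3)2 and 3-phenyl-2-(phenylsulfonyl)oxaziridine (THF, −78 °C) would hydroxylate the C8 enolate of 8 to (4aS,6S,8aS)-6-[(tert-butyldimethylsilyl)oxy]-2-hydroxy-5,5,8a-trimethyl-3,4,4a,5,6,7,8,8a-octahydronaphthalen-1(2H)-one F6.
- Et3SiCl and imidazole would give its triethylsilyl ether F7.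
- KN(SiMe3)2 and PhNTf2 would give (4aS,6S,8aS)-6-[(tert-butyldimethylsilyl)oxy]-5,5,8a-trimethyl-2-[(triethylsilyl)oxy]-3,4,4a,5,6,7,8,8a-octahydronaphthalen-1-yl trifluoromethanesulfonate F8.
- Suzuki–Miyaura coupling of F8 with alkylborane 23 under the conditions of step 11 would give 3β-[(tert-butyldimethylsilyl)oxy]-8-[(triethylsilyl)oxy]-26-nor-8,14-secoursa-8,13-diene F9, a regiodefined silyl enol ether of the C8 ketone.
- Dilute HCl in THF would hydrolyse the enol ether to 27, with C9 protonated to the equatorial side chain.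

Further compounds
F1 | step 2 | (2S,3S)-2-[2-(1,3-dioxolan-2-yl)ethyl]-2-methyl-3-(prop-1-en-2-yl)cyclohexan-1-one | C1CC[C@@H](C(C)=C)[C@@](CCC2OCCO2)(C)C1=O
F2 | step 2 | 3-[(1S,6R)-6-(2-bromopropan-2-yl)-1-methyl-2-oxocyclohexyl]propanal | C1CC[C@@H](C(C)(C)Br)[C@@](CCC=O)(C)C1=O
F3 | step 5 | rac-(4S,5R)-2,4,5-trimethylcyclohex-2-en-1-one | O=C1C[C@@H](C)[C@H](C)C=C1C
F4 | step 5 | rac-(1S,4S,5R)-2,4,5-trimethylcyclohex-2-en-1-ol | O[C@H]1C[C@@H](C)[C@H](C)C=C1C
F5 | step 5 | (1S,4S,5R)-2,4,5-trimethylcyclohex-2-en-1-ol | O[C@H]1C[C@@H](C)[C@H](C)C=C1C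
F6 | step 12 | (4aS,6S,8aS)-6-[(tert-butyldimethylsilyl)oxy]-2-hydroxy-5,5,8a-trimethyl-3,4,4a,5,6,7,8,8a-octahydronaphthalen-1(2H)-one | OC1CC[C@H]2C(C)(C)[C@@H](O[Si](C)(C)C(C)(C)C)CC[C@]2(C)C1=O
F7 | step 12 | (4aS,6S,8aS)-6-[(tert-butyldimethylsilyl)oxy]-5,5,8a-trimethyl-2-[(triethylsilyl)oxy]-3,4,4a,5,6,7,8,8a-octahydronaphthalen-1(2H)-one | CC[Si](CC)(CC)OC1CC[C@H]2C(C)(C)[C@@H](O[Si](C)(C)C(C)(C)C)CC[C@]2(C)C1=O
F8 | step 12 | (4aS,6S,8aS)-6-[(tert-butyldimethylsilyl)oxy]-5,5,8a-trimethyl-2-[(triethylsilyl)oxy]-3,4,4a,5,6,7,8,8a-octahydronaphthalen-1-yl trifluoromethanesulfonate | CC[Si](CC)(CC)OC=1CC[C@H]2C(C)(C)[C@@H](O[Si](C)(C)C(C)(C)C)CC[C@]2(C)C=1OS(=O)(=O)C(F)(F)F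
F9 | step 12 | 3β-[(tert-butyldimethylsilyl)oxy]-8-[(triethylsilyl)oxy]-26-nor-8,14-secoursa-8,13-diene | CC[Si](CC)(CC)OC=1CC[C@H]2C(C)(C)[C@@H](O[Si](C)(C)C(C)(C)C)CC[C@]2(C)C=1CCC1=C(C)CC[C@@]2(C)CC[C@@H](C)[C@H](C)[C@@H]12
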